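**Retrosynthetic overview**

1. The phenol is unmasked last from its silyl ether. The C4 ketone comes from a C4 alcohol that is oxidised only after the (E)-side chain has been built from a homopropargylic alcohol and a benzylic chloride by Zr-catalysed carboalumination and Pd coupling.
2. The C6 carbinol comes from equatorial propargylation of a C6 ketone. Its chair is locked by a C4 hydroxyl set under catalyst control (conjugate borylation/oxidation of a C4=C5 enone) and by the C5 side chain (dianion alkylation, Mukaiyama hydration).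
3. Key step: the six-membered ring and the second quaternary centre (C3a) are made together by a 6-endo hydrogen-atom-transfer radical cyclisation of a cyclopentene onto a tethered β-ethoxy enone. There is no ring-closing aldol.
4. The first quaternary centre (C7a) comes from an Eschenmoser–Claisen rearrangement with chirality transfer from (R)-2,3-dimethylcyclopent-2-enol, itself from a CBS reduction.
5. Ring order: the cyclopentene and the arene are bought; the cyclohexanone ring is the only ring formed (step 4).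

Assumption: every bicyclic intermediate is numbered like the target (C4 ends as the ketone, C6 as the carbinol, C3a/C7a are the ring fusion), even where the naming rules would number it the other way round.

**Route**

Step 1
Reactants: 1 2,3-dimethylcyclopent-2-en-1-one
Product: 2 (R)-2,3-dimethylcyclopent-2-en-1-ol
Conditions: (S)-1-methyl-3,3-diphenyltetrahydro-1H,3H-pyrrolo[1,2-c][1,3,2]oxazaborole (10 mol%), BH3·SMe2, THF, −20 °C; MeOH
Reagents that add atoms: none
Why: Corey–Bakshi–Shibata reduction in which the alkenyl carbon is the large group, so the (S)-catalyst delivers hydride to give the (R)-carbinol that is relayed to C7a in step 2.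

Step 2
Reactants: 2 (R)-2,3-dimethylcyclopent-2-en-1-ol
Product: 4 2-[(1R)-1,2-dimethylcyclopent-2-en-1-yl]-N,N-dimethylacetamide, via ketene N,O-acetal 3 (not isolated)
Conditions: CH3C(OMe)2NMe2 (4 equiv), xylene, 140 °C, sealed tube
Reagents that add atoms: N,N-dimethylacetamide dimethyl acetal, CC(OC)(OC)N(C)C
Why: Eschenmoser–Claisen rearrangement; the suprafacial [3,3] shift on the ring moves the C–O chirality onto the new quaternary carbon (future C7a, R) and leaves the trisubstituted ring alkene needed for step 4.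

Step 3
Reactants: 4 2-[(1R)-1,2-dimethylcyclopent-2-en-1-yl]-N,N-dimethylacetamide
Product: 5 (Z)-1-[(1R)-1,2-dimethylcyclopent-2-en-1-yl]-4-ethoxybut-3-en-2-one
Conditions: (Z)-BrCH=CHOEt, t-BuLi (2 equiv), THF, −78 °C; then 4, −78 to 0 °C; H2O
Reagents that add atoms: (Z)-1-bromo-2-ethoxyethene (used as its lithio derivative), CCO/C=C\Br
Why: Nucleophilic acyl substitution; the lithium hemiaminal from an organolithium and an N,N-dimethylamide is stable until work-up, so the ketone (a vinylogous ester) forms without over-addition.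

Step 4
Reactants: 5 (Z)-1-[(1R)-1,2-dimethylcyclopent-2-en-1-yl]-4-ethoxybut-3-en-2-one
Product: 7 (3aS,7aR)-3a,7a-dimethyl-1,2,3,3a,7,7a-hexahydro-6H-inden-6-one, via ethoxy ketone 6 (not isolated)
Conditions: Fe(acac)3 (30 mol%), PhSiH3 (2.5 equiv), EtOH/(CH2OH)2, 60 °C; then DBU, 60 °C
Reagents that add atoms: none
Why: Metal-hydride hydrogen-atom transfer (Baran-type reductive olefin–enone coupling) makes the tertiary C3a radical, which closes 6-endo onto the alkoxy-bearing β-carbon of the enone as in β-alkoxyacrylate radical cyclisations; the one-carbon link to C7a forces the cis ring fusion and so sets the second quaternary centre, and E1cB loss of ethanol then gives the enone.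

Step 5
Reactants: 7 (3aS,7aR)-3a,7a-dimethyl-1,2,3,3a,7,7a-hexahydro-6H-inden-6-one
Product: 9 (3aR,4S,7aR)-4-hydroxy-3a,7a-dimethyloctahydro-6H-inden-6-one, via boryl ketone 8 (not isolated)
Conditions: CuCl (5 mol%), NaOt-Bu (10 mol%), 1-[2-(diphenylphosphino)ferrocenyl]ethyldicyclohexylphosphine (the appropriate Josiphos enantiomer, 6 mol%), B2pin2, MeOH, THF, rt; then H2O2, pH 7 buffer, 0 °C
Reagents that add atoms: hydrogen peroxide, OO
Why: Copper-catalysed asymmetric conjugate borylation followed by stereoretentive C–B oxidation; the two faces of the cis-dimethyl enone are nearly alike, so the chiral ligand (antipode chosen accordingly) decides that boron adds anti to the angular methyls, setting C4 (S).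

Step 6
Reactants: 9 (3aR,4S,7aR)-4-hydroxy-3a,7a-dimethyloctahydro-6H-inden-6-one
Product: 10 (3aR,4S,5S,7aR)-4-hydroxy-3a,7a-dimethyl-5-(2-methylprop-2-en-1-yl)octahydro-6H-inden-6-one
Conditions: LiN(i-Pr)2 (2.3 equiv), THF, −78 °C; CH2=C(CH3)CH2Br, DMPU, −78 to −40 °C; H2O
Reagents that add atoms: 3-bromo-2-methylprop-1-ene, C=C(C)CBr
Why: Fráter–Seebach-type alkylation of the alkoxide/enolate dianion; C7 is neopentyl so enolisation goes to C5, and the allylic bromide enters anti to the C4 lithium alkoxide to give the 4,5-trans diequatorial product (C5 S), which is also the thermodynamic one.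

Step 7
Reactants: 10 (3aR,4S,5S,7aR)-4-hydroxy-3a,7a-dimethyl-5-(2-methylprop-2-en-1-yl)octahydro-6H-inden-6-one
Product: 11 (3aR,4S,5S,7aR)-4-hydroxy-5-(2-hydroxy-2-methylpropyl)-3a,7a-dimethyloctahydro-6H-inden-6-one
Conditions: Co(acac)2 (20 mol%), PhSiH3, O2 (1 atm), THF, rt
Reagents that add atoms: dioxygen, O=O
Why: Mukaiyama hydration; hydrogen-atom transfer to the only alkene gives the tertiary radical, which is trapped by O2 and reduced to the Markovnikov tertiary alcohol.

Step 8
Reactants: 11 (3aR,4S,5S,7aR)-4-hydroxy-5-(2-hydroxy-2-methylpropyl)-3a,7a-dimethyloctahydro-6H-inden-6-one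
Product: 12 (3aR,4S,5S,6R,7aR)-5-(2-hydroxy-2-methylpropyl)-3a,7a-dimethyl-6-(prop-2-yn-1-yl)octahydro-1H-indene-4,6-diol
Conditions: HC≡CCH2Br, Zn dust, THF/sat. aq NH4Cl, 0 °C to rt
Reagents that add atoms: propargyl bromide, C#CCBr
Why: Barbier propargylation through the allenylzinc (SE2') gives the homopropargylic tertiary alcohol; the equatorial C4 hydroxyl and C5 side chain lock the chair with the C7a methyl axial, so the nucleophile attacks equatorially, anti to that methyl (as with 3,3,5-trimethylcyclohexanone), which sets C6 (R).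

Step 9
Reactants: 13 4-methoxy-2-methylphenol
Product: 14 2-hydroxy-5-methoxy-3-methylbenzaldehyde
Conditions: MgCl2, Et3N, (CH2O)n, MeCN, reflux; 1 M HCl
Reagents that add atoms: formaldehyde (as paraformaldehyde), C=O
Why: Magnesium-mediated ortho-formylation (Casnati–Skattebøl); the magnesium phenoxide directs formaldehyde to the only free ortho position and a second formaldehyde takes up the hydride.

Step 10
Reactants: 14 2-hydroxy-5-methoxy-3-methylbenzaldehyde
Product: 15 2-[(tert-butyldimethylsilyl)oxy]-5-methoxy-3-methylbenzaldehyde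
Conditions: TBSCl, imidazole, DMF, rt
Reagents that add atoms: tert-butyldimethylsilyl chloride, CC(C)(C)[Si](C)(C)Cl
Why: Standard imidazole-promoted silylation; the aryl silyl ether survives Me3Al and is removed by fluoride at the end.

Step 11
Reactants: 15 2-[(tert-butyldimethylsilyl)oxy]-5-methoxy-3-methylbenzaldehyde
Product: 16 {2-[(tert-butyldimethylsilyl)oxy]-5-methoxy-3-methylphenyl}methanol
Conditions: NaBH4, MeOH/THF, −10 °C
Reagents that add atoms: none
Why: Borohydride reduction of the aldehyde, run cold and briefly so the silyl group does not migrate to the benzylic oxygen.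

Step 12
Reactants: 16 {2-[(tert-butyldimethylsilyl)oxy]-5-methoxy-3-methylphenyl}methanol
Product: 18 tert-butyl[2-(chloromethyl)-4-methoxy-6-methylphenoxy]dimethylsilane, via benzyl mesylate 17 (not isolated)
Conditions: MsCl, Et3N, CH2Cl2, 0 °C; then LiCl, DMF, rt
Reagents that add atoms: lithium chloride, [Li+].[Cl-]
Why: Mesylation followed by SN2 displacement with chloride at the activated benzylic carbon.

Step 13
Reactants: 12 (3aR,4S,5S,6R,7aR)-5-(2-hydroxy-2-methylpropyl)-3a,7a-dimethyl-6-(prop-2-yn-1-yl)octahydro-1H-indene-4,6-diol; 18 tert-butyl[2-(chloromethyl)-4-methoxy-6-methylphenoxy]dimethylsilane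
Product: 20 (3aR,4S,5S,6R,7aR)-6-[(2E)-4-{2-[(tert-butyldimethylsilyl)oxy]-5-methoxy-3-methylphenyl}-2-methylbut-2-en-1-yl]-5-(2-hydroxy-2-methylpropyl)-3a,7a-dimethyloctahydro-1H-indene-4,6-diol, via alkenylalane 19 (not isolated)
Conditions: Me3Al (6 equiv), Cp2ZrCl2 (0.5 equiv), ClCH2CH2Cl, rt; then 18, Pd(PPh3)4 (5 mol%), THF, rt; aq KNaC4H4O6
Reagents that add atoms: trimethylaluminium, C[Al](C)C
Why: Negishi zirconium-catalysed syn-carboalumination puts methyl on the internal and aluminium on the terminal alkyne carbon, and palladium-catalysed cross-coupling of the alkenylalane with the benzylic chloride goes with retention, so the trisubstituted alkene is formed as the E isomer only; no ketone is present at this stage.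

Step 14
Reactants: 20 (the silyl-protected triol from step 13)
Product: 21 (3aR,5R,6R,7aR)-6-[(2E)-4-{2-[(tert-butyldimethylsilyl)oxy]-5-methoxy-3-methylphenyl}-2-methylbut-2-en-1-yl]-6-hydroxy-5-(2-hydroxy-2-methylpropyl)-3a,7a-dimethyloctahydro-4H-inden-4-one
Conditions: 1,1,1-triacetoxy-1,1-dihydro-1,2-benziodoxol-3(1H)-one (Dess–Martin periodinane), NaHCO3, CH2Cl2, 0 °C to rt
Reagents that add atoms: none
Why: Dess–Martin oxidation of the only secondary alcohol, leaving both tertiary alcohols untouched; the C5 substituent already sits equatorial, trans to the C6 side chain, so the new α-centre is the stable epimer.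

Step 15
Reactants: 21 (the silyl-protected ketone from step 14)
Product: 22 (3aR,5R,6R,7aR)-6-hydroxy-6-[(2E)-4-(2-hydroxy-5-methoxy-3-methylphenyl)-2-methylbut-2-en-1-yl]-5-(2-hydroxy-2-methylpropyl)-3a,7a-dimethyloctahydro-4H-inden-4-one
Conditions: Bu4NF, AcOH, THF, 0 °C
Reagents that add atoms: none
Why: Fluoride cleavage of the aryl silyl ether, buffered with acetic acid so the β-hydroxy ketone does not undergo retro-aldol or elimination.

**Compound list**

1 | 2,3-dimethylcyclopent-2-en-1-one | CC1=C(C)C(=O)CC1 | starting material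
2 | (R)-2,3-dimethylcyclopent-2-en-1-ol | CC1=C(C)[C@H](O)CC1 | intermediate
3 | 1-{[(1R)-2,3-dimethylcyclopent-2-en-1-yl]oxy}-N,N-dimethylethen-1-amine (ketene N,O-acetal) | CC1=C(C)[C@H](OC(=C)N(C)C)CC1 | intermediate
4 | 2-[(1R)-1,2-dimethylcyclopent-2-en-1-yl]-N,N-dimethylacetamide | CN(C)C(=O)C[C@@]1(C)CCC=C1C | intermediate
5 | (Z)-1-[(1R)-1,2-dimethylcyclopent-2-en-1-yl]-4-ethoxybut-3-en-2-one | CCO/C=C\C(=O)C[C@@]1(C)CCC=C1C | intermediate
6 | (3aR,7aR)-4-ethoxy-3a,7a-dimethyloctahydro-6H-inden-6-one (cis-fused, both C4 epimers) | O=C1C[C@@]2(C)CCC[C@@]2(C)C(OCC)C1 | intermediate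
7 | (3aS,7aR)-3a,7a-dimethyl-1,2,3,3a,7,7a-hexahydro-6H-inden-6-one (cis-fused enone, C4=C5) | O=C1C[C@@]2(C)CCC[C@@]2(C)C=C1 | intermediate
8 | (3aS,4S,7aR)-3a,7a-dimethyl-4-(4,4,5,5-tetramethyl-1,3,2-dioxaborolan-2-yl)octahydro-6H-inden-6-one (boron anti to the angular methyls) | O=C1C[C@@]2(C)CCC[C@@]2(C)[C@@H](B3OC(C)(C)C(C)(C)O3)C1 | intermediate
9 | (3aR,4S,7aR)-4-hydroxy-3a,7a-dimethyloctahydro-6H-inden-6-one (hydroxyl anti to the angular methyls) | O=C1C[C@@]2(C)CCC[C@@]2(C)[C@@H](O)C1 | intermediate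
10 | (3aR,4S,5S,7aR)-4-hydroxy-3a,7a-dimethyl-5-(2-methylprop-2-en-1-yl)octahydro-6H-inden-6-one | O=C1C[C@@]2(C)CCC[C@@]2(C)[C@@H](O)[C@@H]1CC(C)=C | intermediate
11 | (3aR,4S,5S,7aR)-4-hydroxy-5-(2-hydroxy-2-methylpropyl)-3a,7a-dimethyloctahydro-6H-inden-6-one | O=C1C[C@@]2(C)CCC[C@@]2(C)[C@@H](O)[C@@H]1CC(C)(C)O | intermediate
12 | (3aR,4S,5S,6R,7aR)-5-(2-hydroxy-2-methylpropyl)-3a,7a-dimethyl-6-(prop-2-yn-1-yl)octahydro-1H-indene-4,6-diol | C#CC[C@@]1(O)C[C@@]2(C)CCC[C@@]2(C)[C@@H](O)[C@@H]1CC(C)(C)O | intermediate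
13 | 4-methoxy-2-methylphenol | COc1ccc(O)c(C)c1 | starting material
14 | 2-hydroxy-5-methoxy-3-methylbenzaldehyde | COc1cc(C)c(O)c(C=O)c1 | intermediate
15 | 2-[(tert-butyldimethylsilyl)oxy]-5-methoxy-3-methylbenzaldehyde | COc1cc(C)c(O[Si](C)(C)C(C)(C)C)c(C=O)c1 | intermediate
16 | {2-[(tert-butyldimethylsilyl)oxy]-5-methoxy-3-methylphenyl}methanol | COc1cc(C)c(O[Si](C)(C)C(C)(C)C)c(CO)c1 | intermediate
17 | 2-[(tert-butyldimethylsilyl)oxy]-5-methoxy-3-methylbenzyl methanesulfonate | COc1cc(C)c(O[Si](C)(C)C(C)(C)C)c(COS(C)(=O)=O)c1 | intermediate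
18 | tert-butyl[2-(chloromethyl)-4-methoxy-6-methylphenoxy]dimethylsilane | COc1cc(C)c(O[Si](C)(C)C(C)(C)C)c(CCl)c1 | intermediate
19 | (E)-alkenyl(dimethyl)alane from 12, methyl cis to aluminium, the three hydroxyls as dimethylaluminium alkoxides | C[Al](C)/C=C(\C)C[C@@]1(O[Al](C)C)C[C@@]2(C)CCC[C@@]2(C)[C@@H](O[Al](C)C)[C@@H]1CC(C)(C)O[Al](C)C | intermediate
20 | (3aR,4S,5S,6R,7aR)-6-[(2E)-4-{2-[(tert-butyldimethylsilyl)oxy]-5-methoxy-3-methylphenyl}-2-methylbut-2-en-1-yl]-5-(2-hydroxy-2-methylpropyl)-3a,7a-dimethyloctahydro-1H-indene-4,6-diol | COc1cc(C)c(O[Si](C)(C)C(C)(C)C)c(C/C=C(\C)C[C@@]2(O)C[C@@]3(C)CCC[C@@]3(C)[C@@H](O)[C@@H]2CC(C)(C)O)c1 | intermediate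
21 | (3aR,5R,6R,7aR)-6-[(2E)-4-{2-[(tert-butyldimethylsilyl)oxy]-5-methoxy-3-methylphenyl}-2-methylbut-2-en-1-yl]-6-hydroxy-5-(2-hydroxy-2-methylpropyl)-3a,7a-dimethyloctahydro-4H-inden-4-one | COc1cc(C)c(O[Si](C)(C)C(C)(C)C)c(C/C=C(\C)C[C@@]2(O)C[C@@]3(C)CCC[C@@]3(C)C(=O)[C@@H]2CC(C)(C)O)c1 | intermediate
22 | (3aR,5R,6R,7aR)-6-hydroxy-6-[(2E)-4-(2-hydroxy-5-methoxy-3-methylphenyl)-2-methylbut-2-en-1-yl]-5-(2-hydroxy-2-methylpropyl)-3a,7a-dimethyloctahydro-4H-inden-4-one | COc1cc(C)c(O)c(C/C=C(\C)C[C@@]2(O)C[C@@]3(C)CCC[C@@]3(C)C(=O)[C@@H]2CC(C)(C)O)c1 | target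

**Step count**

Total steps: 15. Longest linear sequence: 11 steps (1 to 22 through steps 1–8 and 13–15); the arene branch is 4 steps (9–12).

**Three steps most likely to fail, with fallbacks**

Step 4 (radical cyclisation). The tertiary radical must add to a hindered, electron-rich β-alkoxy enone carbon, and hydrogen-atom transfer to the vinylogous ester itself could compete. The fallback sets out from 4 and returns at 7. Amide 4 is treated with CH2=CHMgBr to give 1-[(1R)-1,2-dimethylcyclopent-2-en-1-yl]but-3-en-2-one F1. The same Fe(acac)3/PhSiH3 conditions then close the ring at the unsubstituted enone terminus, the best-precedented acceptor type, giving (3aS,7aR)-3a,7a-dimethyloctahydro-6H-inden-6-one F2. Dehydrogenation with 2-iodoxybenzoic acid (or Pd(OCOCF3)2/DMSO/O2) can only go towards C5 because C7a is quaternary, and so gives 7.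

Step 5 (catalyst-controlled borylation). The β-carbon is neopentyl and the substrate has almost no facial bias of its own, so everything rests on the ligand. The fallback sets out from 7 and returns at 9. Enone 7 is epoxidised with H2O2 under iminium catalysis by 9-amino-9-deoxy-epi-quinidine trifluoroacetate, again reagent-controlled, to give (3aR,4R,5R,7aR)-4,5-epoxy-3a,7a-dimethyloctahydro-6H-inden-6-one F3 with the oxirane anti to the angular methyls. SmI2 in THF/MeOH at −78 °C then cleaves only the C5–O bond and delivers 9.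

Step 6 (dianion alkylation). Enolisation could go to C7 instead of C5, or the alkoxide could trigger retro-aldol opening. The fallback sets out from 7 and returns at 10, fixing the regiochemistry by putting the substituent on the enone α-carbon first. Enone 7 is iodinated with I2/pyridine to (3aS,7aR)-5-iodo-3a,7a-dimethyl-1,2,3,3a,7,7a-hexahydro-6H-inden-6-one F4. Stille coupling with tributyl(2-methylprop-2-en-1-yl)stannane (Pd(PPh3)4, CuI) gives (3aS,7aR)-3a,7a-dimethyl-5-(2-methylprop-2-en-1-yl)-1,2,3,3a,7,7a-hexahydro-6H-inden-6-one F5. The borylation of step 5 then gives (3aS,4S,5S,7aR)-3a,7a-dimethyl-5-(2-methylprop-2-en-1-yl)-4-(4,4,5,5-tetramethyl-1,3,2-dioxaborolan-2-yl)octahydro-6H-inden-6-one F6, which is not isolated; C5 is protonated to the trans isomer and H2O2 oxidation gives 10.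

**Further compounds**

F1 | step 4 | 1-[(1R)-1,2-dimethylcyclopent-2-en-1-yl]but-3-en-2-one | C=CC(=O)C[C@@]1(C)CCC=C1C
F2 | step 4 | (3aS,7aR)-3a,7a-dimethyloctahydro-6H-inden-6-one | O=C1C[C@@]2(C)CCC[C@@]2(C)CC1
F3 | step 5 | (3aR,4R,5R,7aR)-4,5-epoxy-3a,7a-dimethyloctahydro-6H-inden-6-one | O=C1C[C@@]2(C)CCC[C@@]2(C)[C@H]3O[C@@H]13
F4 | step 6 | (3aS,7aR)-5-iodo-3a,7a-dimethyl-1,2,3,3a,7,7a-hexahydro-6H-inden-6-one | O=C1C[C@@]2(C)CCC[C@@]2(C)C=C1I
F5 | step 6 | (3aS,7aR)-3a,7a-dimethyl-5-(2-methylprop-2-en-1-yl)-1,2,3,3a,7,7a-hexahydro-6H-inden-6-one | O=C1C[C@@]2(C)CCC[C@@]2(C)C=C1CC(C)=C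
F6 | step 6 | (3aS,4S,5S,7aR)-3a,7a-dimethyl-5-(2-methylprop-2-en-1-yl)-4-(4,4,5,5-tetramethyl-1,3,2-dioxaborolan-2-yl)octahydro-6H-inden-6-one | O=C1C[C@@]2(C)CCC[C@@]2(C)[C@@H](B3OC(C)(C)C(C)(C)O3)[C@@H]1CC(C)=C
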